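A direct plan would make the cyclopentene first, as (4R)-4-methyl-4-(triethylsilyloxy)cyclopent-2-enone A1 from (R)-linalool. It would join the lithium enolate of A1 by an aldol addition to a side-chain aldehyde A2 that already carries the acetate and a 2-bromoallyl group, move the ring double bond by a tosylhydrazone reduction, and close the seven-membered ring last by an intramolecular Heck reaction of A3. Its weakest steps would be:
- the aldol coupling of two precious fragments, where C5 and C6 would rest on three substrate biases that must all reinforce each other, with retro-aldol and β-elimination of the silyloxy group as competing paths;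
- the hydrazone formation and reductive transposition, two late steps that only shift a double bond and delete an oxygen, run on a β-hydroxy ketone beside an allylic acetate;
- the final 7-exo Heck closure on the most valuable intermediate, where zerovalent palladium can ionise the allylic acetate and only ring strain decides C1 and the direction of β-hydride elimination.

A2 would also need a long separate sequence in which a nitro group is introduced only to be turned back into a carbonyl.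

**Plan of the new route.** The cuts are: C10=CH2 from a C10 ketone; C1–C2 by a gold-catalysed Conia-ene closure of a C10 enol ether onto a C2≡C3 alkyne carried by the C4 carbinol; C4–CH3 (Felkin–Anh addition to an ynone); C1=C10 (ring-closing metathesis of an enol ether); C5–C6 (auxiliary aldol); C7–C8 (organocatalytic Michael addition); C12–C13 and C11–H (vinylogous aldol of prenal with its own dienol ether, then iminium reduction). The seven-membered ring (C1, C5–C10) arises first (step 10), the five-membered ring (C1–C5) last (step 13). The enabling feature is that C1 lies between C10, whose methylidene is a masked ketone, and the C2=C3 alkene, whose far end C3 sits on the quaternary carbinol C4. The α-carbon of a C10 ketone can therefore close the cyclopentene by 5-endo attack on an alkyne without any reaction at C4. No fragment aldol, no double-bond transposition and no palladium step on an allylic acetate remain; the acetate is introduced last.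

Key step: step 13

Remark: locants C1–C15 are those of the target skeleton. C1 and C5 are the ring-fusion carbons, C2=C3 the ring alkene, C4 the methyl carbinol, C6 the secondary carbinol, C7 the carbon bearing the side chain, C10 the carbon bearing the methylidene; the side chain is C11 (methyl-bearing), C12, C13 (acetoxy-bearing), C14=C15(CH3)2.
Assumption: imide 8 is taken as purchasable; otherwise it is one acylation of commercial (R)-4-benzyl-1,3-oxazolidin-2-one with crotonyl chloride.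

Step 1
Reactants: 1 3-methylbut-2-enal (prenal)
Product: 2 tert-butyl(dimethyl){[(1E)-3-methylbuta-1,3-dien-1-yl]oxy}silane
Conditions: TBSOTf, Et3N, Et2O, 0 °C to rt
Reagents that add atoms: tert-butyldimethylsilyl trifluoromethanesulfonate, CC(C)(C)[Si](C)(C)OS(=O)(=O)C(F)(F)F
Why: Soft enolisation of the enal with a silyl triflate and an amine (silyl dienol ether formation) should give the γ-nucleophilic (E)-dienol ether; no stereocentre is involved.

Step 2
Reactants: 1 3-methylbut-2-enal (prenal); 2 tert-butyl(dimethyl){[(1E)-3-methylbuta-1,3-dien-1-yl]oxy}silane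
Product: 3 (2E,5R)-5-hydroxy-3,7-dimethylocta-2,6-dienal
Conditions: N-tosyltryptophan-derived B-phenyl-1,3,2-oxazaborolidin-5-one (50 mol %, the enantiomer giving 5R), i-PrOH (1.1 equiv), EtCN, −78 °C
Reagents that add atoms: none
Why: Vinylogous Mukaiyama aldol addition of the dienol ether through its γ-carbon to prenal, in which the chiral oxazaborolidinone shields one aldehyde face and so sets C13 (5R), should give the E-enal, so that prenal supplies both halves of C6–C15.

Step 3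
Reactants: 3 (2E,5R)-5-hydroxy-3,7-dimethylocta-2,6-dienal
Product: 4 (2E,5R)-5-{[tert-butyl(dimethyl)silyl]oxy}-3,7-dimethylocta-2,6-dienal
Conditions: TBSCl, imidazole, DMF, rt
Reagents that add atoms: tert-butyldimethylsilyl chloride, CC(C)(C)[Si](C)(C)Cl
Why: Imidazole-assisted silylation masks the C13 hydroxyl as a silyl ether that should survive every later organometallic step.

Step 4
Reactants: 4 (2E,5R)-5-{[tert-butyl(dimethyl)silyl]oxy}-3,7-dimethylocta-2,6-dienal
Product: 5 (3R,5R)-5-{[tert-butyl(dimethyl)silyl]oxy}-3,7-dimethyloct-6-enal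
Conditions: 2-tert-butyl-3-methylimidazolidin-4-one trichloroacetate (20 mol %, the enantiomer giving 3R), diethyl 2,6-dimethyl-1,4-dihydropyridine-3,5-dicarboxylate (1.2 equiv), CHCl3, −30 °C
Reagents that add atoms: none
Why: Iminium-activated conjugate reduction (organocatalytic transfer hydrogenation with a Hantzsch ester) should deliver hydride to one face of the β,β-disubstituted enal under catalyst control, setting C11 (3R) and leaving the isolated trisubstituted alkene untouched.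

Step 5
Reactants: 5 (3R,5R)-5-{[tert-butyl(dimethyl)silyl]oxy}-3,7-dimethyloct-6-enal; 6 but-3-en-2-one (methyl vinyl ketone)
Product: 7 (2R,3R,5R)-5-{[tert-butyl(dimethyl)silyl]oxy}-3,7-dimethyl-2-(3-oxobutyl)oct-6-enal
Conditions: 2-[methoxy(diphenyl)methyl]pyrrolidine (5 mol %, the enantiomer giving 2R), ethyl 3,4-dihydroxybenzoate (20 mol %), 6 (1.5 equiv), neat, 4 °C
Reagents that add atoms: none
Why: Enamine-catalysed Michael addition of the aldehyde to the enone, in which the diarylprolinol ether shields one enamine face, should set C7 (2R) independently of the neighbouring C11 centre.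

Step 6
Reactants: 7 (2R,3R,5R)-5-{[tert-butyl(dimethyl)silyl]oxy}-3,7-dimethyl-2-(3-oxobutyl)oct-6-enal; 8 (4R)-4-benzyl-3-[(2E)-but-2-enoyl]-1,3-oxazolidin-2-one
Product: 10 (4R)-4-benzyl-3-[(2R,3S,4R)-4-{(2R,4R)-4-{[tert-butyl(dimethyl)silyl]oxy}-6-methylhept-5-en-2-yl}-2-ethenyl-3-hydroxy-7-oxooctanoyl]-1,3-oxazolidin-2-one, via dibutylboron dienolate 9 (not isolated)
Conditions: 8, Bu2BOTf, Et3N, CH2Cl2, −78 to 0 °C; then 7, −78 to 0 °C; pH 7 buffer, MeOH, H2O2, 0 °C
Reagents that add atoms: none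
Why: Evans syn-aldol reaction of the deconjugated (Z)-boron dienolate, which reacts at its α-carbon through a Zimmerman–Traxler chair with the auxiliary dictating the enolate face, should set C5 and C6 (2R,3S, syn) under reagent control, in the Felkin sense relative to C7, and spare the less electrophilic methyl ketone.

Step 7
Reactants: 10 (4R)-4-benzyl-3-[(2R,3S,4R)-4-{(2R,4R)-4-{[tert-butyl(dimethyl)silyl]oxy}-6-methylhept-5-en-2-yl}-2-ethenyl-3-hydroxy-7-oxooctanoyl]-1,3-oxazolidin-2-one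
Product: 11 (2R,3S,4R)-4-{(2R,4R)-4-{[tert-butyl(dimethyl)silyl]oxy}-6-methylhept-5-en-2-yl}-2-ethenyl-3-hydroxy-N-methoxy-N-methyl-7-oxooctanamide
Conditions: MeNHOMe·HCl, AlMe3, CH2Cl2, −15 to 0 °C
Reagents that add atoms: N,O-dimethylhydroxylamine hydrochloride, CNOC.Cl
Why: Aluminium-amide transamination (Weinreb amide formation), assisted by the free β-hydroxyl, should release the auxiliary without epimerising C5.

Step 8
Reactants: 11 (2R,3S,4R)-4-{(2R,4R)-4-{[tert-butyl(dimethyl)silyl]oxy}-6-methylhept-5-en-2-yl}-2-ethenyl-3-hydroxy-N-methoxy-N-methyl-7-oxooctanamide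
Product: 12 (2R,3S,4R)-3-{[tert-butyl(dimethyl)silyl]oxy}-4-{(2R,4R)-4-{[tert-butyl(dimethyl)silyl]oxy}-6-methylhept-5-en-2-yl}-2-ethenyl-N-methoxy-N-methyl-7-oxooctanamide
Conditions: TBSOTf (1.1 equiv), 2,6-lutidine, CH2Cl2, −78 °C
Reagents that add atoms: tert-butyldimethylsilyl trifluoromethanesulfonate, CC(C)(C)[Si](C)(C)OS(=O)(=O)C(F)(F)F
Why: Silylation of the secondary alcohol with a silyl triflate stops the δ-hydroxy ketone from forming a cyclic ketal in step 9 and installs the bulky, non-chelating group needed for Felkin–Anh control in step 12.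

Step 9
Reactants: 12 (2R,3S,4R)-3-{[tert-butyl(dimethyl)silyl]oxy}-4-{(2R,4R)-4-{[tert-butyl(dimethyl)silyl]oxy}-6-methylhept-5-en-2-yl}-2-ethenyl-N-methoxy-N-methyl-7-oxooctanamide
Product: 14 (2R,3S,4R)-3-{[tert-butyl(dimethyl)silyl]oxy}-4-{(2R,4R)-4-{[tert-butyl(dimethyl)silyl]oxy}-6-methylhept-5-en-2-yl}-2-ethenyl-N,7-dimethoxy-N-methyloct-7-enamide, via dimethyl ketal 13 (not isolated)
Conditions: HC(OMe)3, MeOH, PPTS (cat.), rt; concentrate; then TMSOTf (1.3 equiv), i-Pr2NEt (1.6 equiv), CH2Cl2, −20 to 20 °C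
Reagents that add atoms: trimethyl orthoformate, COC(OC)OC; methanol, CO
Why: Ketalisation followed by silyl-triflate-mediated loss of methanol (Gassman enol ether synthesis) should deprotonate the oxocarbenium ion at the unhindered methyl group and give the terminal 2-methoxyalkene without a strong base that could touch the acidic C5–H.

Step 10
Reactants: 14 (2R,3S,4R)-3-{[tert-butyl(dimethyl)silyl]oxy}-4-{(2R,4R)-4-{[tert-butyl(dimethyl)silyl]oxy}-6-methylhept-5-en-2-yl}-2-ethenyl-N,7-dimethoxy-N-methyloct-7-enamide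
Product: 15 (1R,6R,7S)-7-{[tert-butyl(dimethyl)silyl]oxy}-6-{(2R,4R)-4-{[tert-butyl(dimethyl)silyl]oxy}-6-methylhept-5-en-2-yl}-N,3-dimethoxy-N-methylcyclohept-2-ene-1-carboxamide
Conditions: second-generation Grubbs catalyst RuCl2(=CHPh)(H2IMes)(PCy3) (5 mol %), 1,4-benzoquinone (10 mol %), toluene (5 mM), 70 °C
Reagents that add atoms: none
Why: Ring-closing metathesis between the monosubstituted vinyl group (initiation site) and the 1,1-disubstituted enol ether should close the seven-membered ring as a 1-methoxycycloheptene with loss of ethene, fixing the enol ether double bond at C1=C10; no stereocentre is created.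

Step 11
Reactants: 15 (1R,6R,7S)-7-{[tert-butyl(dimethyl)silyl]oxy}-6-{(2R,4R)-4-{[tert-butyl(dimethyl)silyl]oxy}-6-methylhept-5-en-2-yl}-N,3-dimethoxy-N-methylcyclohept-2-ene-1-carboxamide
Product: 16 1-[(1R,6R,7S)-7-{[tert-butyl(dimethyl)silyl]oxy}-6-{(2R,4R)-4-{[tert-butyl(dimethyl)silyl]oxy}-6-methylhept-5-en-2-yl}-3-methoxycyclohept-2-en-1-yl]prop-2-yn-1-one
Conditions: HC≡CMgBr (3 equiv), THF, 0 °C; inverse quench into cold pH 7 phosphate buffer
Reagents that add atoms: ethynylmagnesium bromide, C#C[Mg]Br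
Why: Weinreb ketone synthesis, in which the alkynyl Grignard reagent forms a stable chelated tetrahedral adduct that collapses only on work-up, should give the ynone without over-addition.

Step 12
Reactants: 16 1-[(1R,6R,7S)-7-{[tert-butyl(dimethyl)silyl]oxy}-6-{(2R,4R)-4-{[tert-butyl(dimethyl)silyl]oxy}-6-methylhept-5-en-2-yl}-3-methoxycyclohept-2-en-1-yl]prop-2-yn-1-one
Product: 18 triethyl{[(2R)-2-[(1R,6R,7S)-7-{[tert-butyl(dimethyl)silyl]oxy}-6-{(2R,4R)-4-{[tert-butyl(dimethyl)silyl]oxy}-6-methylhept-5-en-2-yl}-3-methoxycyclohept-2-en-1-yl]but-3-yn-2-yl]oxy}silane, via tertiary alcohol 17 (not isolated)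
Conditions: MeLi, CeCl3, THF, −78 °C; then TESOTf, 2,6-lutidine, −78 to 0 °C
Reagents that add atoms: methyllithium, [Li]C; triethylsilyl trifluoromethanesulfonate, CC[Si](CC)(CC)OS(=O)(=O)C(F)(F)F
Why: 1,2-Addition of the non-basic organocerium reagent to the ynone under Felkin–Anh control (C6 with its bulky silyloxy group anti to the incoming methyl, ring carbon C1 inside) should set C4 in the configuration of the target, and the alkoxide is silylated in the same flask.

Step 13
Reactants: 18 triethyl{[(2R)-2-[(1R,6R,7S)-7-{[tert-butyl(dimethyl)silyl]oxy}-6-{(2R,4R)-4-{[tert-butyl(dimethyl)silyl]oxy}-6-methylhept-5-en-2-yl}-3-methoxycyclohept-2-en-1-yl]but-3-yn-2-yl]oxy}silane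
Product: 19 (3S,3aR,4S,5R,8aS)-4-{[tert-butyl(dimethyl)silyl]oxy}-5-{(2R,4R)-4-{[tert-butyl(dimethyl)silyl]oxy}-6-methylhept-5-en-2-yl}-3-methyl-3-[(triethylsilyl)oxy]-3,3a,4,5,6,7-hexahydroazulen-8(8aH)-one (azulene locants as in the name of the target)
Conditions: Ph3PAuCl (5 mol %), AgBF4 (5 mol %), CH2Cl2, H2O (5 equiv), 23 °C
Reagents that add atoms: water, O
Why: Cationic monovalent gold activates the terminal alkyne, and the enol ether carbon C1 attacks C2 anti to the metal to give a C3 vinylgold species and a C10 oxocarbenium ion; water turns the latter into the ketone with loss of methanol, and protodeauration leaves the C2=C3 alkene. The closest known reaction type is the gold-catalysed Conia-ene-type carbocyclisation of silyl enol ethers onto alkynes, including its 5-endo-dig mode on cyclic enol ethers. The five-membered ring (C1–C5) is closed in the 5-endo-dig mode, the seven-membered ring being already in place. The new stereocentre C1 is controlled by the tether, since the alkyne hangs from C4 on C5 and can reach C1 only from the face that carries C4, which makes the ring fusion cis. The step needs C1 and not C9 as the nucleophile, which the enol ether position fixed by the metathesis secures, and it needs the enol ether to outrun the side-chain alkene, which its much higher nucleophilicity secures; no free carbocation is formed, so no alkene can migrate. The quaternary carbinol C4 and the C2=C3 alkene of the target thus arise without any reaction at C4.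

Step 14
Reactants: 19 (3S,3aR,4S,5R,8aS)-4-{[tert-butyl(dimethyl)silyl]oxy}-5-{(2R,4R)-4-{[tert-butyl(dimethyl)silyl]oxy}-6-methylhept-5-en-2-yl}-3-methyl-3-[(triethylsilyl)oxy]-3,3a,4,5,6,7-hexahydroazulen-8(8aH)-one
Product: 20 {[(3S,3aR,4S,5R,8aS)-4-{[tert-butyl(dimethyl)silyl]oxy}-5-{(2R,4R)-4-{[tert-butyl(dimethyl)silyl]oxy}-6-methylhept-5-en-2-yl}-3-methyl-8-methylidene-3,3a,4,5,6,7,8,8a-octahydroazulen-3-yl]oxy}(triethyl)silane
Conditions: Zn, CH2Br2, TiCl4 (Lombardo reagent), THF/CH2Cl2, 0 to 23 °C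
Reagents that add atoms: dibromomethane, BrCBr
Why: Lombardo methylenation (zinc–titanium methylene reagent) should convert the ketone into the C10 methylidene under non-basic conditions, so that the epimerisable C1 and the β,γ-alkene are not disturbed.

Step 15
Reactants: 20 {[(3S,3aR,4S,5R,8aS)-4-{[tert-butyl(dimethyl)silyl]oxy}-5-{(2R,4R)-4-{[tert-butyl(dimethyl)silyl]oxy}-6-methylhept-5-en-2-yl}-3-methyl-8-methylidene-3,3a,4,5,6,7,8,8a-octahydroazulen-3-yl]oxy}(triethyl)silane
Product: 21 (3S,3aR,4S,5R,8aS)-5-[(2R,4R)-4-hydroxy-6-methylhept-5-en-2-yl]-3-methyl-8-methylidene-3,3a,4,5,6,7,8,8a-octahydroazulene-3,4-diol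
Conditions: HF·pyridine (excess), pyridine, THF, 0 to 40 °C
Reagents that add atoms: none
Why: Fluoride-mediated cleavage of the three silyl ethers under pyridine buffering should liberate the triol without ionising the tertiary allylic alcohol.

Step 16
Reactants: 21 (3S,3aR,4S,5R,8aS)-5-[(2R,4R)-4-hydroxy-6-methylhept-5-en-2-yl]-3-methyl-8-methylidene-3,3a,4,5,6,7,8,8a-octahydroazulene-3,4-diol
Product: 22 (4R,6R)-6-[(3S,3aR,4S,5R,8aS)-3,4-dihydroxy-3-methyl-8-methylidene-3,3a,4,5,6,7,8,8a-octahydroazulen-5-yl]-2-methylhept-2-en-4-yl acetate (target)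
Conditions: Ac2O (1.2 equiv), pyridine, CH2Cl2, −20 to 0 °C
Reagents that add atoms: acetic anhydride, CC(=O)OC(C)=O
Why: Sterically differentiated acylation should acetylate only the unhindered allylic C13 hydroxyl, since the C6 hydroxyl is flanked by two tertiary ring carbons and the C4 hydroxyl is tertiary.

## Compound list

1 | 3-methylbut-2-enal (prenal) | CC(C)=CC=O | starting material
2 | tert-butyl(dimethyl){[(1E)-3-methylbuta-1,3-dien-1-yl]oxy}silane | C=C(C)/C=C/O[Si](C)(C)C(C)(C)C | intermediate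
3 | (2E,5R)-5-hydroxy-3,7-dimethylocta-2,6-dienal | O=C/C=C(C)/C[C@@H](O)C=C(C)C | intermediate
4 | (2E,5R)-5-{[tert-butyl(dimethyl)silyl]oxy}-3,7-dimethylocta-2,6-dienal | O=C/C=C(C)/C[C@@H](O[Si](C)(C)C(C)(C)C)C=C(C)C | intermediate
5 | (3R,5R)-5-{[tert-butyl(dimethyl)silyl]oxy}-3,7-dimethyloct-6-enal | O=CC[C@H](C)C[C@@H](O[Si](C)(C)C(C)(C)C)C=C(C)C | intermediate
6 | but-3-en-2-one (methyl vinyl ketone) | C=CC(C)=O | starting material
7 | (2R,3R,5R)-5-{[tert-butyl(dimethyl)silyl]oxy}-3,7-dimethyl-2-(3-oxobutyl)oct-6-enal | CC(=O)CC[C@H]([C@H](C)C[C@@H](O[Si](C)(C)C(C)(C)C)C=C(C)C)C=O | intermediate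
8 | (4R)-4-benzyl-3-[(2E)-but-2-enoyl]-1,3-oxazolidin-2-one | C/C=C/C(=O)N1[C@H](Cc2ccccc2)COC1=O | starting material
9 | dibutylboron (Z)-dienolate of 8 | C=C/C=C(\OB(CCCC)CCCC)N1[C@H](Cc2ccccc2)COC1=O | intermediate
10 | (4R)-4-benzyl-3-[(2R,3S,4R)-4-{(2R,4R)-4-{[tert-butyl(dimethyl)silyl]oxy}-6-methylhept-5-en-2-yl}-2-ethenyl-3-hydroxy-7-oxooctanoyl]-1,3-oxazolidin-2-one | CC(=O)CC[C@H]([C@H](C)C[C@@H](O[Si](C)(C)C(C)(C)C)C=C(C)C)[C@H](O)[C@H](C(=O)N1[C@H](Cc2ccccc2)COC1=O)C=C | intermediate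
11 | (2R,3S,4R)-4-{(2R,4R)-4-{[tert-butyl(dimethyl)silyl]oxy}-6-methylhept-5-en-2-yl}-2-ethenyl-3-hydroxy-N-methoxy-N-methyl-7-oxooctanamide | CC(=O)CC[C@H]([C@H](C)C[C@@H](O[Si](C)(C)C(C)(C)C)C=C(C)C)[C@H](O)[C@H](C(=O)N(C)OC)C=C | intermediate
12 | (2R,3S,4R)-3-{[tert-butyl(dimethyl)silyl]oxy}-4-{(2R,4R)-4-{[tert-butyl(dimethyl)silyl]oxy}-6-methylhept-5-en-2-yl}-2-ethenyl-N-methoxy-N-methyl-7-oxooctanamide | CC(=O)CC[C@H]([C@H](C)C[C@@H](O[Si](C)(C)C(C)(C)C)C=C(C)C)[C@H](O[Si](C)(C)C(C)(C)C)[C@H](C(=O)N(C)OC)C=C | intermediate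
13 | (2R,3S,4R)-3-{[tert-butyl(dimethyl)silyl]oxy}-4-{(2R,4R)-4-{[tert-butyl(dimethyl)silyl]oxy}-6-methylhept-5-en-2-yl}-2-ethenyl-N,7,7-trimethoxy-N-methyloctanamide (dimethyl ketal of 12) | COC(C)(OC)CC[C@H]([C@H](C)C[C@@H](O[Si](C)(C)C(C)(C)C)C=C(C)C)[C@H](O[Si](C)(C)C(C)(C)C)[C@H](C(=O)N(C)OC)C=C | intermediate
14 | (2R,3S,4R)-3-{[tert-butyl(dimethyl)silyl]oxy}-4-{(2R,4R)-4-{[tert-butyl(dimethyl)silyl]oxy}-6-methylhept-5-en-2-yl}-2-ethenyl-N,7-dimethoxy-N-methyloct-7-enamide | C=C(OC)CC[C@H]([C@H](C)C[C@@H](O[Si](C)(C)C(C)(C)C)C=C(C)C)[C@H](O[Si](C)(C)C(C)(C)C)[C@H](C(=O)N(C)OC)C=C | intermediate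
15 | (1R,6R,7S)-7-{[tert-butyl(dimethyl)silyl]oxy}-6-{(2R,4R)-4-{[tert-butyl(dimethyl)silyl]oxy}-6-methylhept-5-en-2-yl}-N,3-dimethoxy-N-methylcyclohept-2-ene-1-carboxamide | COC1=C[C@@H](C(=O)N(C)OC)[C@@H](O[Si](C)(C)C(C)(C)C)[C@@H]([C@H](C)C[C@@H](O[Si](C)(C)C(C)(C)C)C=C(C)C)CC1 | intermediate
16 | 1-[(1R,6R,7S)-7-{[tert-butyl(dimethyl)silyl]oxy}-6-{(2R,4R)-4-{[tert-butyl(dimethyl)silyl]oxy}-6-methylhept-5-en-2-yl}-3-methoxycyclohept-2-en-1-yl]prop-2-yn-1-one | COC1=C[C@@H](C(=O)C#C)[C@@H](O[Si](C)(C)C(C)(C)C)[C@@H]([C@H](C)C[C@@H](O[Si](C)(C)C(C)(C)C)C=C(C)C)CC1 | intermediate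
17 | (2R)-2-[(1R,6R,7S)-7-{[tert-butyl(dimethyl)silyl]oxy}-6-{(2R,4R)-4-{[tert-butyl(dimethyl)silyl]oxy}-6-methylhept-5-en-2-yl}-3-methoxycyclohept-2-en-1-yl]but-3-yn-2-ol | COC1=C[C@@H]([C@@](C)(O)C#C)[C@@H](O[Si](C)(C)C(C)(C)C)[C@@H]([C@H](C)C[C@@H](O[Si](C)(C)C(C)(C)C)C=C(C)C)CC1 | intermediate
18 | triethyl{[(2R)-2-[(1R,6R,7S)-7-{[tert-butyl(dimethyl)silyl]oxy}-6-{(2R,4R)-4-{[tert-butyl(dimethyl)silyl]oxy}-6-methylhept-5-en-2-yl}-3-methoxycyclohept-2-en-1-yl]but-3-yn-2-yl]oxy}silane | COC1=C[C@@H]([C@@](C)(O[Si](CC)(CC)CC)C#C)[C@@H](O[Si](C)(C)C(C)(C)C)[C@@H]([C@H](C)C[C@@H](O[Si](C)(C)C(C)(C)C)C=C(C)C)CC1 | intermediate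
19 | (3S,3aR,4S,5R,8aS)-4-{[tert-butyl(dimethyl)silyl]oxy}-5-{(2R,4R)-4-{[tert-butyl(dimethyl)silyl]oxy}-6-methylhept-5-en-2-yl}-3-methyl-3-[(triethylsilyl)oxy]-3,3a,4,5,6,7-hexahydroazulen-8(8aH)-one | O=C1CC[C@H]([C@H](C)C[C@H](C=C(C)C)O[Si](C)(C)C(C)(C)C)[C@H](O[Si](C)(C)C(C)(C)C)[C@H]2[C@@H]1C=C[C@]2(C)O[Si](CC)(CC)CC | intermediate
20 | {[(3S,3aR,4S,5R,8aS)-4-{[tert-butyl(dimethyl)silyl]oxy}-5-{(2R,4R)-4-{[tert-butyl(dimethyl)silyl]oxy}-6-methylhept-5-en-2-yl}-3-methyl-8-methylidene-3,3a,4,5,6,7,8,8a-octahydroazulen-3-yl]oxy}(triethyl)silane | C=C1CC[C@H]([C@H](C)C[C@H](C=C(C)C)O[Si](C)(C)C(C)(C)C)[C@H](O[Si](C)(C)C(C)(C)C)[C@H]2[C@@H]1C=C[C@]2(C)O[Si](CC)(CC)CC | intermediate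
21 | (3S,3aR,4S,5R,8aS)-5-[(2R,4R)-4-hydroxy-6-methylhept-5-en-2-yl]-3-methyl-8-methylidene-3,3a,4,5,6,7,8,8a-octahydroazulene-3,4-diol | C=C1CC[C@H]([C@H](C)C[C@H](C=C(C)C)O)[C@H](O)[C@H]2[C@@H]1C=C[C@]2(C)O | intermediate
22 | (4R,6R)-6-[(3S,3aR,4S,5R,8aS)-3,4-dihydroxy-3-methyl-8-methylidene-3,3a,4,5,6,7,8,8a-octahydroazulen-5-yl]-2-methylhept-2-en-4-yl acetate | C=C1CC[C@H]([C@H](C)C[C@H](C=C(C)C)OC(C)=O)[C@H](O)[C@H]2[C@@H]1C=C[C@]2(C)O | target

Total step count: 16. Longest linear sequence: 16 steps (1 to 22).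

## Steps most likely to fail

**Step 13 (gold-catalysed cyclisation).** The enol ether may be hydrolysed to the ketone before the carbon–carbon bond forms, the alkyne may be hydrated, or the β,γ-unsaturated ketone may epimerise at C1. The fallback replaces π-acid catalysis by a palladium enolate coupling and sets out from 18. Mild hydrolysis of the enol ether (oxalic acid on wet silica gel, CH2Cl2) would give the cycloheptanone F1. Iodination of the alkyne (N-iodosuccinimide, AgNO3 cat., acetone) would give the iodoalkyne F2. cis-Reduction with diimide (2-nitrobenzenesulfonohydrazide, Et3N) would give the (Z)-vinyl iodide F3. Intramolecular α-alkenylation of the ketone enolate (Pd2(dba)3, PPh3, NaOt-Bu, THF, 60 °C) should then close the cyclopentene and return to 19. Only the C1 enolate can reach the alkenylpalladium centre, so ring size fixes the regiochemistry.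

**Step 9 (enol ether formation).** Methanol may be lost toward C9 to give the internal enol ether, or a silyl ether may be lost during the acidic ketalisation. The fallback uses kinetic deprotonation instead of ketal elimination and sets out from 12. Treatment with LiN(i-Pr)2 at −78 °C and TBSCl/HMPA would give the terminal tert-butyldimethylsilyl enol ether F4; the C6 oxygen is already silylated, so the unhindered ketone methyl is the kinetic site. Ring-closing metathesis as in step 10 would give the cyclic silyl enol ether F5, ethynylmagnesium bromide the ynone F6, and MeLi/CeCl3 followed by TESOTf the triethylsilyl ether F7. The gold-catalysed cyclisation of this silyl enol ether (Ph3PAuCl, AgBF4, CH2Cl2/MeOH) comes back to the route at 19.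

**Step 12 (methyl addition to the ynone).** Facial selectivity may be poor or inverted, or the acidic C5–H of the ynone may be removed. The fallback inverts the order in which the two C4 substituents are introduced and sets out from 15. Methylmagnesium bromide would give the methyl ketone F8, and ethynylcerium dichloride (from HC≡CMgBr and CeCl3) followed by TESOTf would then deliver the alkyne to the face that the methyl group took before. Whichever face of the C4 carbonyl is intrinsically preferred, one of the two orders should therefore lead to 18, where the fallback rejoins the route.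

## Further compounds

F1 | step 13 | (3R,4S,5R)-4-{[tert-butyl(dimethyl)silyl]oxy}-5-{(2R,4R)-4-{[tert-butyl(dimethyl)silyl]oxy}-6-methylhept-5-en-2-yl}-3-{(2R)-2-[(triethylsilyl)oxy]but-3-yn-2-yl}cycloheptan-1-one | O=C1C[C@@H]([C@@](C)(O[Si](CC)(CC)CC)C#C)[C@@H](O[Si](C)(C)C(C)(C)C)[C@@H]([C@H](C)C[C@@H](O[Si](C)(C)C(C)(C)C)C=C(C)C)CC1
F2 | step 13 | (3R,4S,5R)-4-{[tert-butyl(dimethyl)silyl]oxy}-5-{(2R,4R)-4-{[tert-butyl(dimethyl)silyl]oxy}-6-methylhept-5-en-2-yl}-3-{(2R)-4-iodo-2-[(triethylsilyl)oxy]but-3-yn-2-yl}cycloheptan-1-one | O=C1C[C@@H]([C@@](C)(O[Si](CC)(CC)CC)C#CI)[C@@H](O[Si](C)(C)C(C)(C)C)[C@@H]([C@H](C)C[C@@H](O[Si](C)(C)C(C)(C)C)C=C(C)C)CC1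
F3 | step 13 | (3R,4S,5R)-4-{[tert-butyl(dimethyl)silyl]oxy}-5-{(2R,4R)-4-{[tert-butyl(dimethyl)silyl]oxy}-6-methylhept-5-en-2-yl}-3-{(2R,3Z)-4-iodo-2-[(triethylsilyl)oxy]but-3-en-2-yl}cycloheptan-1-one | O=C1C[C@@H]([C@@](C)(O[Si](CC)(CC)CC)/C=C\I)[C@@H](O[Si](C)(C)C(C)(C)C)[C@@H]([C@H](C)C[C@@H](O[Si](C)(C)C(C)(C)C)C=C(C)C)CC1
F4 | step 9 | (2R,3S,4R)-3,7-bis{[tert-butyl(dimethyl)silyl]oxy}-4-{(2R,4R)-4-{[tert-butyl(dimethyl)silyl]oxy}-6-methylhept-5-en-2-yl}-2-ethenyl-N-methoxy-N-methyloct-7-enamide | C=C(O[Si](C)(C)C(C)(C)C)CC[C@H]([C@H](C)C[C@@H](O[Si](C)(C)C(C)(C)C)C=C(C)C)[C@H](O[Si](C)(C)C(C)(C)C)[C@H](C(=O)N(C)OC)C=C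
F5 | step 9 | (1R,6R,7S)-3,7-bis{[tert-butyl(dimethyl)silyl]oxy}-6-{(2R,4R)-4-{[tert-butyl(dimethyl)silyl]oxy}-6-methylhept-5-en-2-yl}-N-methoxy-N-methylcyclohept-2-ene-1-carboxamide | CC(C)(C)[Si](C)(C)OC1=C[C@@H](C(=O)N(C)OC)[C@@H](O[Si](C)(C)C(C)(C)C)[C@@H]([C@H](C)C[C@@H](O[Si](C)(C)C(C)(C)C)C=C(C)C)CC1
F6 | step 9 | 1-[(1R,6R,7S)-3,7-bis{[tert-butyl(dimethyl)silyl]oxy}-6-{(2R,4R)-4-{[tert-butyl(dimethyl)silyl]oxy}-6-methylhept-5-en-2-yl}cyclohept-2-en-1-yl]prop-2-yn-1-one | CC(C)(C)[Si](C)(C)OC1=C[C@@H](C(=O)C#C)[C@@H](O[Si](C)(C)C(C)(C)C)[C@@H]([C@H](C)C[C@@H](O[Si](C)(C)C(C)(C)C)C=C(C)C)CC1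
F7 | step 9 | {[(2R)-2-[(1R,6R,7S)-3,7-bis{[tert-butyl(dimethyl)silyl]oxy}-6-{(2R,4R)-4-{[tert-butyl(dimethyl)silyl]oxy}-6-methylhept-5-en-2-yl}cyclohept-2-en-1-yl]but-3-yn-2-yl]oxy}(triethyl)silane | CC(C)(C)[Si](C)(C)OC1=C[C@@H]([C@@](C)(O[Si](CC)(CC)CC)C#C)[C@@H](O[Si](C)(C)C(C)(C)C)[C@@H]([C@H](C)C[C@@H](O[Si](C)(C)C(C)(C)C)C=C(C)C)CC1
F8 | step 12 | 1-[(1R,6R,7S)-7-{[tert-butyl(dimethyl)silyl]oxy}-6-{(2R,4R)-4-{[tert-butyl(dimethyl)silyl]oxy}-6-methylhept-5-en-2-yl}-3-methoxycyclohept-2-en-1-yl]ethan-1-one | COC1=C[C@@H](C(C)=O)[C@@H](O[Si](C)(C)C(C)(C)C)[C@@H]([C@H](C)C[C@@H](O[Si](C)(C)C(C)(C)C)C=C(C)C)CC1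
A1 | direct plan | (4R)-4-methyl-4-[(triethylsilyl)oxy]cyclopent-2-en-1-one | O=C1C=C[C@](C)(O[Si](CC)(CC)CC)C1
A2 | direct plan | (4R,6R,7R)-10-bromo-7-formyl-2,6-dimethylundeca-2,10-dien-4-yl acetate | C=C(Br)CC[C@H]([C@H](C)C[C@H](C=C(C)C)OC(C)=O)C=O
A3 | direct plan | (4R,6R,7R)-10-bromo-7-[(S)-hydroxy{(1R,5S)-5-methyl-5-[(triethylsilyl)oxy]cyclopent-2-en-1-yl}methyl]-2,6-dimethylundeca-2,10-dien-4-yl acetate | C=C(Br)CC[C@H]([C@H](C)C[C@H](C=C(C)C)OC(C)=O)[C@H](O)[C@H]1C=CC[C@]1(C)O[Si](CC)(CC)CC
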